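**Retrosynthetic overview**
1. Target ⇐ enantioselective hydrogenation of the furan C6a=C11a bond of the corresponding aromatic pterocarpene (a benzofuran); both stereocentres are set in the last step.
2. Pterocarpene ⇐ one-pot Pd enolate arylation/cyclodehydration of a tricyclic pyranochromanone with 2-bromo-5-methoxyphenol (builds the furan ring and brings in ring D).
3. Pyranochromanone ⇐ Friedel–Crafts acylation/O-cyclisation of 2,2-dimethylchroman-5,7-diol with 3-chloropropanoic acid (ring B).
4. 2,2-Dimethylchroman-5,7-diol ⇐ phloroglucinol + isoprene.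
5. Ring order: dimethyldihydropyran → pyranone (ring B) → aromatic furan (ring C) → reduction to the cis-dihydrofuran.

Assumption: the facial sense of the Ru–NHC catalyst in step 5 cannot be predicted for this substrate; the route is written with the (R,R)-ligand, the first run is checked against (6aS,11aS) by chiral HPLC/ECD, and the (S,S)-ligand is used instead if the antipode forms.

Pterocarpan numbering is used for 11–13: ring A C1–C4, C4a, O5, C6, C6a, ring D C6b–C10a, O11, C11a, C11b. The target is (6aS,11aS), cis-fused.

**Step 1**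
Reactants: 1 phloroglucinol; 2 isoprene
Product: 3 2,2-dimethylchroman-5,7-diol
Conditions: 2 (0.8 equiv), 85% H3PO4, xylene, 30–35 °C (1 in excess)
Reagents that add atoms: isoprene (2), CC(=C)C=C
Why: Acid-catalysed Friedel–Crafts prenylation followed by hydroalkoxylation (chroman annulation): the prenyl cation C-alkylates any of the three equivalent positions of the C3-symmetric triol and the tertiary cation is trapped by a flanking OH, so only one mono-chroman can form, and excess 1 suppresses bis-annulation.

**Step 2**
Reactants: 3 2,2-dimethylchroman-5,7-diol; 4 3-chloropropanoic acid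
Product: 6 5-hydroxy-2,2-dimethyl-3,4,8,9-tetrahydro-2H,10H-pyrano[2,3-f]chromen-10-one, via 8-(3-chloropropanoyl)-2,2-dimethylchroman-5,7-diol 5 (not isolated)
Conditions: 4 (1.1 equiv), TfOH, 50 °C; then 2 M aq NaOH, 0 °C → rt; HCl to pH 3; chromatography
Reagents that add atoms: 3-chloropropanoic acid (4), OC(=O)CCCl
Why: Friedel–Crafts acylation of the phloroglucinol-type ring followed by intramolecular Williamson (or E1cB/oxa-Michael) closure onto the only ortho-OH; C8, between O1 and 7-OH, is the position 5,7-dihydroxychromans generally favour for electrophiles, and 6, whose free OH is para to C=O and not chelated, is far more polar than the two chelated linear isomers from C6 attack and is separated from them.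

**Step 3**
Reactants: 6 pyranochromanone phenol; 7 chloromethyl methyl ether
Product: 8 5-(methoxymethoxy)-2,2-dimethyl-3,4,8,9-tetrahydro-2H,10H-pyrano[2,3-f]chromen-10-one
Conditions: MOMCl (1.3 equiv), iPr2NEt (2 equiv), CH2Cl2, 0 °C → rt
Reagents that add atoms: chloromethyl methyl ether (7), COCCl
Why: O-alkylation (MOM protection) of the acidic para-acyl phenol, so that the ketone can be enolised in step 4 without a deactivating para-phenoxide.

**Step 4**
Reactants: 8 MOM-protected pyranochromanone; 9 2-bromo-5-methoxyphenol
Product: 12 dimethyldihydropyrano-pterocarpene phenol, via α-aryl chromanone 10 (not isolated), via MOM-protected pterocarpene 11 (not isolated)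
Conditions: Pd(OAc)2 (5 mol %), rac-2-(di-tert-butylphosphino)-1,1'-binaphthyl (10 mol %), NaOtBu (2.5 equiv), toluene, 80 °C; then 3 M HCl/MeOH, 60 °C
Reagents that add atoms: 2-bromo-5-methoxyphenol (9), COc1ccc(Br)c(O)c1
Why: Pd-catalysed ketone enolate α-arylation (Buchwald–Hartwig type) with the free o-bromophenol, then acid cyclodehydration of the 2'-hydroxy-α-aryl ketone to the benzofuran while the same acid removes the MOM group; both the one-pot ketone/o-bromophenol benzofuran synthesis and α-arylation of 4-chromanones are known, and the bromide fixes OMe para to the new C–C bond.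

**Step 5**
Reactants: 12 dimethyldihydropyrano-pterocarpene phenol
Product: 13 (6aS,11aS)-configured target pterocarpan
Conditions: Ru((R,R)-SINpEt)2 catalyst (5 mol %, preformed from [Ru(cod)(2-methylallyl)2], (R,R)-SINpEt·HBF4, KOtBu), H2 (60 bar), toluene, 40 °C
Reagents that add atoms: none
Why: Proposed new method: a chiral Ru–bis(NHC) catalyst binds one π-face of the benzofuran and delivers H2 syn across the tetrasubstituted C6a=C11a bond, breaking the furan aromaticity and creating both stereocentres at once (syn addition can only give the cis ring fusion, the catalyst selects the face leading to 6aS,11aS); the closest known reaction types are Ru–NHC-catalysed asymmetric hydrogenation of 2-aryl- and 2-alkylbenzofurans to 2,3-dihydrobenzofurans and Pd/C hydrogenation of pterocarpenes to racemic cis-pterocarpans.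

**Compound list**
1 | phloroglucinol (benzene-1,3,5-triol) | Oc1cc(O)cc(O)c1 | starting material
2 | isoprene (2-methylbuta-1,3-diene) | CC(=C)C=C | starting material
3 | 2,2-dimethylchroman-5,7-diol | CC1(C)CCc2c(O)cc(O)cc2O1 | intermediate
4 | 3-chloropropanoic acid | OC(=O)CCCl | starting material
5 | 8-(3-chloropropanoyl)-2,2-dimethylchroman-5,7-diol | CC1(C)CCc2c(O)cc(O)c(C(=O)CCCl)c2O1 | intermediate (not isolated)
6 | 5-hydroxy-2,2-dimethyl-3,4,8,9-tetrahydro-2H,10H-pyrano[2,3-f]chromen-10-one (angular tricycle; ketone carbon flanked by both ring oxygens, free OH para to C=O) | CC1(C)CCc2c(O)cc3OCCC(=O)c3c2O1 | intermediate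
7 | chloromethyl methyl ether (MOMCl) | COCCl | starting material
8 | 5-(methoxymethoxy)-2,2-dimethyl-3,4,8,9-tetrahydro-2H,10H-pyrano[2,3-f]chromen-10-one | CC1(C)CCc2c(OCOC)cc3OCCC(=O)c3c2O1 | intermediate
9 | 2-bromo-5-methoxyphenol | COc1ccc(Br)c(O)c1 | starting material
10 | rac-9-(2-hydroxy-4-methoxyphenyl)-5-(methoxymethoxy)-2,2-dimethyl-3,4,8,9-tetrahydro-2H,10H-pyrano[2,3-f]chromen-10-one | CC1(C)CCc2c(OCOC)cc3OCC(c4ccc(OC)cc4O)C(=O)c3c2O1 | intermediate (not isolated)
11 | 9-methoxy-3-(methoxymethoxy)-6a,11a-didehydropterocarpan (6H-benzofuro[3,2-c]chromene core) carrying a 2,2-dimethyl-3,4-dihydro-2H-pyran fused at C1 (ring O) and C2 (CH2) | COc1ccc2c(c1)oc1c2COc2cc(OCOC)c3CCC(C)(C)Oc3c21 | intermediate (not isolated)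
12 | 3-hydroxy-9-methoxy-6a,11a-didehydropterocarpan carrying the same C1(O)/C2(CH2)-fused 2,2-dimethyldihydropyran | COc1ccc2c(c1)oc1c2COc2cc(O)c3CCC(C)(C)Oc3c21 | intermediate
13 | (6aS,11aS)-3-hydroxy-9-methoxypterocarpan carrying the C1(O)/C2(CH2)-fused 2,2-dimethyl-3,4-dihydro-2H-pyran, cis-fused (CNP0207547.1) | COc1ccc2c(c1)O[C@@H]1c3c(cc(O)c4c3OC(C)(C)CC4)OC[C@H]21 | target

**Totals**
Total step count: 5. Longest linear sequence: 5 (1 → 3 → 6 → 8 → 12 → 13).

**Three steps most likely to fail**

Step 2 (C8 versus C6 acylation, and possible acid-induced migration of the chroman ring in TfOH). The regiochemistry is the main uncertainty of the route; 6 is recognised by the absence of a chelated OH signal near δ 12–13. Fallback, from 1 back to 8, with every position fixed by symmetry or by the single available ortho site: phloroglucinol 1 is acylated while still symmetric with 4 (TfOH, 80 °C) to 3-chloro-1-(2,4,6-trihydroxyphenyl)propan-1-one F1, which 2 M NaOH closes to 5,7-dihydroxychroman-4-one F2. The non-chelated 7-OH is capped with 7 and iPr2NEt to give 5-hydroxy-7-(methoxymethoxy)chroman-4-one F3. The chelated 5-OH is etherified with 3-chloro-3-methylbut-1-yne (CuCl2 cat., DBU, MeCN) to 7-(methoxymethoxy)-5-[(2-methylbut-3-yn-2-yl)oxy]chroman-4-one F4. Heating in xylene (140 °C) effects aryl propargyl Claisen rearrangement, [1,5]-H shift and oxa-6π closure, which can only engage C6, giving 5-(methoxymethoxy)-2,2-dimethyl-8,9-dihydro-2H,10H-pyrano[2,3-f]chromen-10-one F5. H2, Pd/C in EtOAc saturates the chromene C=C and delivers 8.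

Step 4 (ring-opening of the chromanone enolate by β-elimination, diarylation, or poor coupling of the hindered 2,6-dioxygenated aryl ketone). Fallback, from 6 back to 12, without palladium or protection: 6 is condensed with purchased O-(3-methoxyphenyl)hydroxylamine hydrochloride (NOc1cccc(OC)c1 as the HCl salt) in EtOH to the O-(3-methoxyphenyl) oxime of 6 F6. Heating with MsOH or HCl/dioxane (70–100 °C) then drives [3,3]-sigmatropic rearrangement of the ene-hydroxylamine tautomer, rearomatisation and ring closure with loss of ammonia (the oxygen analogue of the Fischer indole synthesis) to give 12. The minor isomer from closure ortho to OMe is removed by chromatography.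

Step 5 (a tetrasubstituted, ring-embedded benzofuran C=C with a free phenol may hydrogenate slowly or with low ee). Fallback, from 10 to 13, setting the stereocentres by reduction of a ketone instead of the heteroarene: step 4 is quenched with aqueous NH4Cl before the acid stage and 10 is isolated. Asymmetric transfer hydrogenation with dynamic kinetic resolution through the labile α-stereocentre (RuCl(p-cymene)[(S,S)-TsDPEN], HCO2H/Et3N, EtOAc, 40 °C) gives (9S,10S)-9-(2-hydroxy-4-methoxyphenyl)-5-(methoxymethoxy)-2,2-dimethyl-3,4,9,10-tetrahydro-2H,8H-pyrano[2,3-f]chromen-10-ol F7, the cis-isoflavan-4-ol. HCl/MeOH at rt ionises the benzylic C–OH, the 2'-phenol closes the cis-fused dihydrofuran with the C6a configuration retained, and the MOM group is lost, giving 13.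

**Further compounds**
F1 | step 2 | 3-chloro-1-(2,4,6-trihydroxyphenyl)propan-1-one | O=C(CCCl)c1c(O)cc(O)cc1O
F2 | step 2 | 5,7-dihydroxychroman-4-one | O=C1CCOc2cc(O)cc(O)c12
F3 | step 2 | 5-hydroxy-7-(methoxymethoxy)chroman-4-one | COCOc1cc(O)c2C(=O)CCOc2c1
F4 | step 2 | 7-(methoxymethoxy)-5-[(2-methylbut-3-yn-2-yl)oxy]chroman-4-one | COCOc1cc(OC(C)(C)C#C)c2C(=O)CCOc2c1
F5 | step 2 | 5-(methoxymethoxy)-2,2-dimethyl-8,9-dihydro-2H,10H-pyrano[2,3-f]chromen-10-one | CC1(C)C=Cc2c(OCOC)cc3OCCC(=O)c3c2O1
F6 | step 4 | O-(3-methoxyphenyl) oxime of 5-hydroxy-2,2-dimethyl-3,4,8,9-tetrahydro-2H,10H-pyrano[2,3-f]chromen-10-one | CC1(C)CCc2c(O)cc3OCCC(=NOc4cccc(OC)c4)c3c2O1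
F7 | step 5 | (9S,10S)-9-(2-hydroxy-4-methoxyphenyl)-5-(methoxymethoxy)-2,2-dimethyl-3,4,9,10-tetrahydro-2H,8H-pyrano[2,3-f]chromen-10-ol | COc1ccc(c(O)c1)[C@H]1COc2cc(OCOC)c3CCC(C)(C)Oc3c2[C@H]1O
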